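**Plan**

Ring numbering used throughout: C1 carbonyl, C2 (methyl), C3, C4 (OH), C5 (geranylgeranyl), C6 (CH2).
Retrosynthesis: remove the O-silyl group; cut C1–C6 and then C1–C2 so that C1 becomes carbon monoxide; then cut C3–C4 (propyne + enal), C5=C6 (formaldehyde), C4/C5 (acetonitrile) and C5–C1' (geranylgeranyl bromide).
Enabling feature: C1 is a ketone carbon lying between the sp2 carbon C2 and the C6 methylene, and C6 hangs on the methine C5 next to the oxygenated C4. A C2 alkenyl iodide and a C6 alkylborane can therefore be stitched together by CO, and the C5–H/C6–B pair comes from hydroboration of a C5=C6 methylidene under control of C4–O.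
Forward order: the chain is built first (steps 1–4), then C4 (step 5), the Z-iodoalkene (step 6) and the silyl ether (step 7); the only ring arises in step 8 by one-pot hydroboration and carbonylative ring closure, and step 9 frees the alcohol.
Stereochemistry: C4 from catalyst-controlled alkynylation; C5 from substrate-controlled anti hydroboration next to C4 (open-chain anti = 4,5-cis in the ring); C2=C3 geometry from trans-hydroalumination; the chain E-alkenes from geranylgeraniol.

Key step: step 8

Assumption: in step 5 the (R,R)-ProPhenol–zinc catalyst is taken to deliver the alkynyl group to the Re face of the aldehyde of 8, which gives the (4S) carbinol; should the facial sense be the reverse, the (S,S)-ligand is used and nothing else changes.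

**Route**

Step 1
Reactants: 1 (2E,6E,10E)-geranylgeraniol
Product: 2 (2E,6E,10E)-geranylgeranyl bromide
Conditions: PBr3 (0.4 equiv), Et2O, −10 → 0 °C
Reagents that add atoms: phosphorus tribromide, BrP(Br)Br
Why: Bromination of the primary allylic alcohol with PBr3 (SN2 displacement of the phosphite ester by bromide) at low temperature should give the bromide without allylic transposition or loss of the 2E geometry.

Step 2
Reactants: 2 (2E,6E,10E)-geranylgeranyl bromide; 3 acetonitrile
Product: 5 (4E,8E,12E)-5,9,13,17-tetramethyloctadeca-4,8,12,16-tetraenenitrile, via lithioacetonitrile 4 (not isolated)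
Conditions: 3 (4 equiv), LiN(iPr)2 (3.5 equiv), THF, −78 °C; then 2, −78 → −30 °C
Reagents that add atoms: none
Why: Alkylation of lithioacetonitrile (SN2 at the primary allylic bromide) should add the two carbons that become C4 and C5, the excess of anion suppressing dialkylation.

Step 3
Reactants: 5 (4E,8E,12E)-5,9,13,17-tetramethyloctadeca-4,8,12,16-tetraenenitrile
Product: 7 (4E,8E,12E)-5,9,13,17-tetramethyloctadeca-4,8,12,16-tetraenal, via N-diisobutylaluminio aldimine 6 (not isolated)
Conditions: iBu2AlH (1.2 equiv), CH2Cl2, −78 °C; then H2O, aq. potassium sodium tartrate (KNaC4H4O6), rt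
Reagents that add atoms: water, O
Why: Partial reduction of the nitrile by iBu2AlH stops at the N-aluminated aldimine, whose hydrolysis should give the aldehyde without touching the trisubstituted alkenes (nitrile-to-aldehyde reduction).

Step 4
Reactants: 7 (4E,8E,12E)-5,9,13,17-tetramethyloctadeca-4,8,12,16-tetraenal
Product: 8 (4E,8E,12E)-5,9,13,17-tetramethyl-2-methylideneoctadeca-4,8,12,16-tetraenal
Conditions: 37% aq. HCHO (1.1 equiv), pyrrolidine (10 mol %), EtCO2H (10 mol %), iPrOH, 45 °C
Reagents that add atoms: formaldehyde, C=O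
Why: Amine/acid-catalysed Mannich condensation with formaldehyde followed by loss of the amine (organocatalytic α-methylenation of an aldehyde) should install the C5=C6 methylidene, and the product has no α-hydrogen left for a second condensation.

Step 5
Reactants: 8 (4E,8E,12E)-5,9,13,17-tetramethyl-2-methylideneoctadeca-4,8,12,16-tetraenal; 9 propyne
Product: 11 (4S,7E,11E,15E)-8,12,16,20-tetramethyl-5-methylidenehenicosa-7,11,15,19-tetraen-2-yn-4-ol, via methyl(prop-1-ynyl)zinc 10 (not isolated)
Conditions: 9 (3 equiv), Me2Zn (3 equiv), (R,R)-ProPhenol (20 mol %), Ph3PO (40 mol %), toluene, 0 °C; then H2O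
Reagents that add atoms: none
Why: Catalytic enantioselective alkynylation of an aldehyde: the zinc alkynylide 10 made from propyne and Me2Zn adds 1,2 to the enal inside the dinuclear zinc–ProPhenol complex, which should deliver it to the Re face and so set C4 as S; this carbon is not touched again.

Step 6
Reactants: 11 (4S,7E,11E,15E)-8,12,16,20-tetramethyl-5-methylidenehenicosa-7,11,15,19-tetraen-2-yn-4-ol
Product: 13 (2Z,4R,7E,11E,15E)-2-iodo-8,12,16,20-tetramethyl-5-methylidenehenicosa-2,7,11,15,19-pentaen-4-ol, via cyclic alkenylalanate 12 (not isolated)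
Conditions: NaAlH2(OCH2CH2OMe)2 (1.6 equiv), THF, 0 °C → rt; EtOAc, 0 °C; then I2 (1.5 equiv), THF, −78 °C; aq. Na2S2O3
Reagents that add atoms: iodine, II
Why: Hydroxyl-directed trans-hydroalumination of the propargylic alcohol places aluminium on the methyl-bearing alkyne carbon inside a five-membered alkoxyalanate, and iodinolysis of the C–Al bond with retention should give the Z-iodoalkene with iodine cis to C4, the isolated alkenes being inert to the hydride (the C4 descriptor changes by CIP priority only).

Step 7
Reactants: 13 (2Z,4R,7E,11E,15E)-2-iodo-8,12,16,20-tetramethyl-5-methylidenehenicosa-2,7,11,15,19-pentaen-4-ol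
Product: 14 tert-butyl{[(2Z,4R,7E,11E,15E)-2-iodo-8,12,16,20-tetramethyl-5-methylidenehenicosa-2,7,11,15,19-pentaen-4-yl]oxy}dimethylsilane
Conditions: TBSCl (1.5 equiv), imidazole (3 equiv), DMF, 0 °C → rt
Reagents that add atoms: tert-butyldimethylsilyl chloride, CC(C)(C)[Si](C)(C)Cl
Why: Imidazole-promoted silyl ether formation masks the O–H against the borane and the base of step 8 and supplies the bulky allylic OR group on which the hydroboration selectivity relies.

Step 8
Reactants: 14 tert-butyl{[(2Z,4R,7E,11E,15E)-2-iodo-8,12,16,20-tetramethyl-5-methylidenehenicosa-2,7,11,15,19-pentaen-4-yl]oxy}dimethylsilane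
Product: 16 (4S,5S)-4-[(tert-butyldimethylsilyl)oxy]-2-methyl-5-[(2E,6E,10E)-3,7,11,15-tetramethylhexadeca-2,6,10,14-tetraen-1-yl]cyclohex-2-en-1-one, via B-alkyl-9-BBN 15 (not isolated)
Conditions: 9-BBN-H (1.3 equiv), THF, 0 °C → rt; then Pd(PPh3)4 (5 mol %), K3PO4 (3 equiv), CO (1 atm), THF–dioxane (0.01 M), rt → 45 °C
Reagents that add atoms: carbon monoxide, [C-]#[O+]
Why: 9-BBN-H should add only to the C5=C6 methylidene, the one 1,1-disubstituted alkene among four trisubstituted ones, putting boron on C6 and hydrogen on C5 from the face fixed by the adjacent C4 silyloxy stereocentre (acyclic 1,2-induction giving the anti product, which is 4,5-cis once C3–C6 lie in the ring), so the new C5 stereocentre is substrate-controlled by C4. Zerovalent palladium then inserts into the C2–I bond, CO inserts to give the acylpalladium iodide whose carbonyl carbon becomes C1, base-assisted transfer of the primary C6 alkyl group from boron to palladium gives a seven-membered acyl(alkyl)palladacycle, and reductive elimination forms the C1–C6 bond and closes the six-membered ring. The closest known reaction type is the intramolecular carbonylative Suzuki–Miyaura coupling of an iodoalkene with a B-alkyl-9-BBN generated by hydroboration of a tethered alkene, which gives cyclic enones. The closure is formally a [5+1] annulation with CO as the one-carbon unit, and it is feasible because the Z geometry of the alkenyl iodide holds C2 and the C4–C5–C6 arm on the same side of the double bond. The step needs CO insertion to outrun direct alkyl transfer to the alkenylpalladium (which would close a cyclopentene); the CO atmosphere should secure this, since insertion into an alkenyl–palladium bond is fast while B-alkyl transmetalation is slow and base-dependent, and high dilution keeps the coupling intramolecular. K3PO4 near room temperature should leave the C4 silyl ether and the new γ-silyloxy enone untouched.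

Step 9
Reactants: 16 (4S,5S)-4-[(tert-butyldimethylsilyl)oxy]-2-methyl-5-[(2E,6E,10E)-3,7,11,15-tetramethylhexadeca-2,6,10,14-tetraen-1-yl]cyclohex-2-en-1-one
Product: 17 (4S,5S)-4-hydroxy-2-methyl-5-[(2E,6E,10E)-3,7,11,15-tetramethylhexadeca-2,6,10,14-tetraen-1-yl]cyclohex-2-en-1-one (target)
Conditions: HF·pyridine, pyridine, THF, 0 °C → rt
Reagents that add atoms: none
Why: Desilylation with pyridine-buffered HF should free the C4 hydroxyl under conditions too mild for dehydration of the γ-hydroxy enone to a phenol or for epimerisation.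

**Compound list**

1 | (2E,6E,10E)-geranylgeraniol | OC/C=C(\C)CC/C=C(\C)CC/C=C(\C)CCC=C(C)C | starting material
2 | (2E,6E,10E)-geranylgeranyl bromide | BrC/C=C(\C)CC/C=C(\C)CC/C=C(\C)CCC=C(C)C | intermediate
3 | acetonitrile | CC#N | starting material
4 | lithioacetonitrile (cyanomethyllithium) | [Li+].[CH2-]C#N | intermediate
5 | (4E,8E,12E)-5,9,13,17-tetramethyloctadeca-4,8,12,16-tetraenenitrile | N#CCC/C=C(\C)CC/C=C(\C)CC/C=C(\C)CCC=C(C)C | intermediate
6 | N-diisobutylaluminio aldimine of 7 | CC(C)C[Al](CC(C)C)N=CCC/C=C(\C)CC/C=C(\C)CC/C=C(\C)CCC=C(C)C | intermediate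
7 | (4E,8E,12E)-5,9,13,17-tetramethyloctadeca-4,8,12,16-tetraenal | O=CCC/C=C(\C)CC/C=C(\C)CC/C=C(\C)CCC=C(C)C | intermediate
8 | (4E,8E,12E)-5,9,13,17-tetramethyl-2-methylideneoctadeca-4,8,12,16-tetraenal | O=CC(=C)C/C=C(\C)CC/C=C(\C)CC/C=C(\C)CCC=C(C)C | intermediate
9 | propyne | CC#C | starting material
10 | methyl(prop-1-yn-1-yl)zinc | C[Zn]C#CC | intermediate
11 | (4S,7E,11E,15E)-8,12,16,20-tetramethyl-5-methylidenehenicosa-7,11,15,19-tetraen-2-yn-4-ol | CC#C[C@H](C(=C)C/C=C(\C)CC/C=C(\C)CC/C=C(\C)CCC=C(C)C)O | intermediate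
12 | sodium alkenylalanate in which aluminium (two 2-methoxyethoxy ligands) bridges the C4 oxygen and C2 of the new C2=C3 bond in a five-membered ring (C4 R) | [Na+].CC1=C[C@H](C(=C)C/C=C(\C)CC/C=C(\C)CC/C=C(\C)CCC=C(C)C)O[Al-]1(OCCOC)OCCOC | intermediate
13 | (2Z,4R,7E,11E,15E)-2-iodo-8,12,16,20-tetramethyl-5-methylidenehenicosa-2,7,11,15,19-pentaen-4-ol | C/C(I)=C/[C@H](C(=C)C/C=C(\C)CC/C=C(\C)CC/C=C(\C)CCC=C(C)C)O | intermediate
14 | tert-butyl{[(2Z,4R,7E,11E,15E)-2-iodo-8,12,16,20-tetramethyl-5-methylidenehenicosa-2,7,11,15,19-pentaen-4-yl]oxy}dimethylsilane | C/C(I)=C/[C@H](C(=C)C/C=C(\C)CC/C=C(\C)CC/C=C(\C)CCC=C(C)C)O[Si](C)(C)C(C)(C)C | intermediate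
15 | 9-{(2R,3S,4Z)-3-[(tert-butyldimethylsilyl)oxy]-5-iodo-2-[(2E,6E,10E)-3,7,11,15-tetramethylhexadeca-2,6,10,14-tetraen-1-yl]hex-4-en-1-yl}-9-borabicyclo[3.3.1]nonane | C/C(I)=C/[C@H]([C@H](CB1C2CCCC1CCC2)C/C=C(\C)CC/C=C(\C)CC/C=C(\C)CCC=C(C)C)O[Si](C)(C)C(C)(C)C | intermediate
16 | (4S,5S)-4-[(tert-butyldimethylsilyl)oxy]-2-methyl-5-[(2E,6E,10E)-3,7,11,15-tetramethylhexadeca-2,6,10,14-tetraen-1-yl]cyclohex-2-en-1-one | CC(C)=CCC/C(C)=C/CC/C(C)=C/CC/C(C)=C/C[C@H]1CC(=O)C(C)=C[C@H]1O[Si](C)(C)C(C)(C)C | intermediate
17 | (4S,5S)-4-hydroxy-2-methyl-5-[(2E,6E,10E)-3,7,11,15-tetramethylhexadeca-2,6,10,14-tetraen-1-yl]cyclohex-2-en-1-one | CC(C)=CCC/C(C)=C/CC/C(C)=C/CC/C(C)=C/C[C@H]1CC(=O)C(C)=C[C@H]1O | target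

**Step count and risks**

Total step count: 9. Longest linear sequence: 9 steps (from 1).

Steps most likely to fail:

1. Step 8. What may go wrong: alkyl transfer to the alkenylpalladium before CO insertion (closure of a five-membered ring without the carbonyl), β-hydride elimination of the alkylpalladium, or insufficient facial selectivity in the hydroboration of the methylidene. The fallback replaces the catalytic carbonylative coupling by an ionic acylation; it sets out from 14 and comes back at 16. Methoxycarbonylation of the alkenyl iodide (PdCl2(PPh3)2, CO, MeOH, Et3N, DMF, 50 °C) should give the methyl (2Z)-enoate F1, which now carries C1. Hydroboration with 9-BBN-H and oxidation with NaBO3 should give the primary alcohol F2 under the same 1,2-induction, and diastereomers can be separated at this stage. An Appel reaction (I2, PPh3, imidazole, CH2Cl2) gives the primary iodide F3. Iodine–lithium exchange with t-BuLi (2.2 equiv, Et2O–pentane, −100 → −78 °C) and attack of the C6 alkyllithium on the ester carbonyl, held close by the Z-alkene, should then close the ring to 16.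

2. Step 5. What may go wrong: poor or reversed facial selectivity in the alkynyl transfer, or slow 1,2-addition that lets the 2-substituted acrolein oligomerise. The fallback replaces catalytic C–C bond formation by a reagent-controlled ketone reduction; it sets out from 8 and comes back at 11. Addition of MeC≡CMgBr (THF, −78 °C) gives the racemic carbinol F4, and MnO2 (CH2Cl2, rt) oxidises this doubly activated alcohol to the enynone F5. A Midland reduction with (S)-Alpine-Borane (THF, rt), in which the linear propynyl group acts as the small substituent, should return 11.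

3. Step 4. What may go wrong: migration of the skipped C=C into conjugation through the dienamine, or Michael-type oligomerisation of the product under the amine catalyst. The fallback makes the methylidene by a Horner–Wadsworth–Emmons reaction before the aldehyde oxidation level is reached and bypasses steps 2 and 3 as well; it sets out from 2 and comes back at 8. Alkylation of triethyl phosphonoacetate with 2 (NaH, THF–DMF, 0 °C → rt) gives the phosphonate F6. Reaction with aqueous formaldehyde and K2CO3 gives the 2-methylidene ester F7, reduction with iBu2AlH (2.2 equiv, CH2Cl2, −78 °C) gives the allylic alcohol F8, and MnO2 (CH2Cl2, rt) gives 8 under neutral conditions.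

Further compounds
F1 | step 8 | methyl (2Z,4R,7E,11E,15E)-4-[(tert-butyldimethylsilyl)oxy]-2,8,12,16,20-pentamethyl-5-methylidenehenicosa-2,7,11,15,19-pentaenoate | C/C(C(=O)OC)=C/[C@H](C(=C)C/C=C(\C)CC/C=C(\C)CC/C=C(\C)CCC=C(C)C)O[Si](C)(C)C(C)(C)C
F2 | step 8 | methyl (2Z,4R,5S,7E,11E,15E)-4-[(tert-butyldimethylsilyl)oxy]-5-(hydroxymethyl)-2,8,12,16,20-pentamethylhenicosa-2,7,11,15,19-pentaenoate | C/C(C(=O)OC)=C/[C@H]([C@H](CO)C/C=C(\C)CC/C=C(\C)CC/C=C(\C)CCC=C(C)C)O[Si](C)(C)C(C)(C)C
F3 | step 8 | methyl (2Z,4R,5R,7E,11E,15E)-4-[(tert-butyldimethylsilyl)oxy]-5-(iodomethyl)-2,8,12,16,20-pentamethylhenicosa-2,7,11,15,19-pentaenoate | C/C(C(=O)OC)=C/[C@H]([C@H](CI)C/C=C(\C)CC/C=C(\C)CC/C=C(\C)CCC=C(C)C)O[Si](C)(C)C(C)(C)C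
F4 | step 5 | racemic (7E,11E,15E)-8,12,16,20-tetramethyl-5-methylidenehenicosa-7,11,15,19-tetraen-2-yn-4-ol | CC#CC(O)C(=C)C/C=C(\C)CC/C=C(\C)CC/C=C(\C)CCC=C(C)C
F5 | step 5 | (7E,11E,15E)-8,12,16,20-tetramethyl-5-methylidenehenicosa-7,11,15,19-tetraen-2-yn-4-one | CC#CC(=O)C(=C)C/C=C(\C)CC/C=C(\C)CC/C=C(\C)CCC=C(C)C
F6 | step 4 | ethyl (4E,8E,12E)-2-(diethoxyphosphoryl)-5,9,13,17-tetramethyloctadeca-4,8,12,16-tetraenoate (racemic) | CCOC(=O)C(C/C=C(\C)CC/C=C(\C)CC/C=C(\C)CCC=C(C)C)P(=O)(OCC)OCC
F7 | step 4 | ethyl (4E,8E,12E)-5,9,13,17-tetramethyl-2-methylideneoctadeca-4,8,12,16-tetraenoate | CCOC(=O)C(=C)C/C=C(\C)CC/C=C(\C)CC/C=C(\C)CCC=C(C)C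
F8 | step 4 | (4E,8E,12E)-5,9,13,17-tetramethyl-2-methylideneoctadeca-4,8,12,16-tetraen-1-ol | OCC(=C)C/C=C(\C)CC/C=C(\C)CC/C=C(\C)CCC=C(C)C
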